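The rate constants belong to no real substance; the rest is arithmetic.

The amounts are 10 mM of substrate against 10.5 mM of partner, with 0.500 mM of protic impurity beside them, and the recipes part on when and how warm these go in.

all flasks: protic impurity 0.500 mM; time 15 s
- delta: substrate 10 mM; partner 10.5 mM (fed, over 10 s); the addition at −10 °C, then warmed to 20 °C; the feed brings no volume worth counting
- zeta: substrate 10 mM (in portions, 5, over 10 s); partner 10.5 mM; first portion at the start, last at 10 s; temperature 20 °C
- gamma: substrate 10 mM (fed, over 2.5 s); partner 10.5 mM; all else is in the flask from the start; the feed brings no volume worth counting; temperature 20 °C
- epsilon: substrate 10 mM (fed, over 10 s); partner 10.5 mM; all else is in the flask from the start; the feed brings no volume worth counting; temperature 20 °C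
- beta: substrate 10 mM; partner 10.5 mM (fed, over 10 s); all else is in the flask from the start; the feed brings no volume worth counting; temperature 20 °C

    crystals ⇌ target, rate k1*(cs1 - [target]) while solid is left; crystals form when [target] > cs1 (cs1 = 0.11 mM, k1 = 18 s⁻¹)
    substrate → open intermediate (k2 = 0.10 s⁻¹, Ea2 = 71.0 kJ mol⁻¹)
    partner + protic impurity → quenched reagent (k3 = 49 M⁻¹ s⁻¹, Ea3 = 40.0 kJ mol⁻¹)
    partner → second intermediate (k4 = 0.18 s⁻¹, Ea4 = 68.0 kJ mol⁻¹)
    substrate + target ⇌ idle adduct, settled at all times (K5 = 61 M⁻¹, ΔH5 = −9.00 kJ mol⁻¹)
    open intermediate + second intermediate → target (k6 = 2.0 M⁻¹ s⁻¹, Ea6 = 42.0 kJ mol⁻¹)
    2 second intermediate → homo product (k7 = 0.027 M⁻¹ s⁻¹, Ea7 = 66.0 kJ mol⁻¹)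
    (constants at 20 °C)

- percentages count the substrate that a species holds: one idle adduct counts as two
- target is meant together with its idle adduct and crystals
- two of one species on the left: rate k times its square, two consumed each time
- solid, in amounts per volume of the solution: crystals
- all constants are for 20 °C and move with temperature by the activation energies and enthalpies
- in an amount of target, one idle adduct counts as one target

- the best flask by amount of target, in percent of the substrate charged; "all alike" if 1.5 percentage points covers them all (delta / zeta / gamma / epsilon / beta / all alike)
- amount of target at the end, in percent of the substrate charged, delta
- amount of target at the end, in percent of the substrate charged, zeta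
- amount of target at the end, in percent of the substrate charged, gamma
- amount of target at the end, in percent of the substrate charged, epsilon
- amount of target at the end, in percent of the substrate charged, beta

Something looks contradictory here. Substrate opens with a half-life of 6.93 s and partner turns into second intermediate with a half-life of 3.85 s, both less than half of the 15 s allowed, so you expect a flask near its end. Yet the target must still be built by the coupling of the two intermediates, and that is where you should look. Take the coupling time, one over the coupling rate constant times the substrate charge, 50.0 s: the time in which two intermediates of equal concentration c, both at that charge, fall to half, since c then falls as c₀/(1 + t/tc). The two numbers go together because the coupling time is longer than the wait for opening, 10.0 s, so control has passed from the feeding steps to the coupling, the rate-limiting step.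

My reckoning follows from this. Opening and the change of partner are first-order, so both intermediates appear from the first moment and the wait cannot be subtracted as dead time; instead I take T, the time left after half of any feed, and start both clocks together there, which is a rough choice. The filled fraction of each intermediate rises as one minus an exponential with its own rate constant, and the integral of the product of the two fractions over T is the window W, the time at full charge that the rising intermediates are worth; I then take the share coupled as W/(W + tc). For gamma, T is 13.8 s and W is 4.69 s, which gives 8.57%. For epsilon, T is 10.0 s and W is 2.40 s, which gives 4.57%. To rank the flasks I count the time left after half of the fed charge is in, and for delta, cold during its feed, the time after the feed, and that favours gamma.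

The forecast, reasoning that “target forms slowly, and 15 s is far from completion”, also names gamma, but puts gamma at 8.8%, above my figure, with delta 1.05%, zeta 5.85%, epsilon 5.8% and beta 6.4%.

The simulation gives gamma as best, at 8.86%, with delta 1.05%, zeta 5.84%, epsilon 5.82% and beta 6.43%, as the forecast said. At 15.0 s gamma still holds 65.6% as open intermediate and 8.46 mM of second intermediate, so its charge is waiting to couple. Left until 150 s, gamma has T of 149 s and a window of 137 s, which gives 73.3%, and the run reads 72.5%.

For delta left until 1.0 min, T counts from the end of the cold feed and is 50.0 s, the window is 38.1 s, and so the coupling time gives 43.2%. The simulation gives 42.7%, with 56.6% still open intermediate.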